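**Retrosynthetic overview**

1. The target comes from its bis(benzyl ether) by hydrogenolysis, this from a 4-aroyl butanolide by Felkin–Anh hydride addition, and the ketone from a 4-(1-arylprop-1-enyl) butanolide by ozonolysis. Both arenes are bought; the butanolide is the only ring that is built, and it is built once, in the key step.
2. Key disconnection: C3–C4 of the butanolide (ring atoms O1, C2 carbonyl, C3, C4, C5). A ring-contracting Johnson–Claisen rearrangement of a 2-alkylidene-4,7-dihydro-1,3-dioxepine, assembled in the flask from a (Z)-2-ene-1,4-diol and a trimethyl orthoester, turns the seven-membered ring into the five-membered lactone.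
3. Enabling feature: once the exocyclic carbinol carbon on C4 (C-a) is an alkene carbon, O=C2–C3–C4–C(a)=C is a γ,δ-unsaturated acyl unit. Because ring atoms O1–C5 also hang on C4, the departing allylic oxygen and O1 belong to one (Z)-ene-1,4-diol. Its single carbinol centre relays chirality to C4 and C3 and is then excised as acetaldehyde.
4. The diol comes from (R)-but-3-yn-2-ol, an aryl Grignard reagent and formaldehyde (anti-arylmagnesiation, then hydroxymethylation). The orthoester comes from a 3-arylpropanenitrile (Pinner), itself from a benzylic bromide and LiCH2CN.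

Key step: step 5

Assumption: exchange of the orthoester with the (Z)-ene-1,4-diol is taken to reach the cyclic seven-membered orthoester before any [3,3] shift, as is usual for (Z)-but-2-ene-1,4-diol; 1, 2 and 6 are taken as catalogue compounds.

**Route**

Step 1
Reactants: 1 1-(benzyloxy)-4-bromo-2-methoxybenzene; 2 (R)-but-3-yn-2-ol
Product: 5 (2Z,4R)-3-[4-(benzyloxy)-3-methoxyphenyl]pent-2-ene-1,4-diol, via arylmagnesium bromide 3 (not isolated), via vinylmagnesium chelate 4 (not isolated)
Conditions: 1, Mg, THF, 45 °C (gives 3); 2, i-PrMgCl (1.0 equiv), THF, 0 °C; then 3 (2.0 equiv), CuI (15 mol%), 0 → 55 °C; then (CH2O)n (excess), 0 °C → rt; aq NH4Cl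
Reagents that add atoms: formaldehyde (from paraformaldehyde), C=O
Why: CuI-catalysed anti-carbomagnesiation of a propargylic magnesium alkoxide should deliver the aryl group to the alkyne carbon next to the carbinol and magnesium to the terminal carbon, held cis to the alkoxide in the five-membered chelate 4, and hydroxymethylation of that vinylmagnesium with retention fixes the (Z) geometry while the carbinol centre is untouched.

Step 2
Reactants: 6 [4-(benzyloxy)-3-methoxyphenyl]methanol
Product: 7 1-(benzyloxy)-4-(bromomethyl)-2-methoxybenzene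
Conditions: PBr3 (0.4 equiv), Et2O, 0 °C; used at once
Reagents that add atoms: phosphorus tribromide, BrP(Br)Br
Why: Bromination of a primary benzylic alcohol through its phosphite ester (SN2) is routine, no stereocentre is involved and the aryl benzyl ether is inert.

Step 3
Reactants: 7 1-(benzyloxy)-4-(bromomethyl)-2-methoxybenzene
Product: 8 3-[4-(benzyloxy)-3-methoxyphenyl]propanenitrile
Conditions: MeCN (3 equiv), n-BuLi (3 equiv), THF, −78 °C; then 7, −78 → −20 °C
Reagents that add atoms: acetonitrile, CC#N
Why: SN2 alkylation of lithioacetonitrile by the reactive benzylic bromide should be clean, with excess anion at low temperature suppressing dialkylation.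

Step 4
Reactants: 8 3-[4-(benzyloxy)-3-methoxyphenyl]propanenitrile
Product: 10 1-(benzyloxy)-2-methoxy-4-(3,3,3-trimethoxypropyl)benzene, via imidate hydrochloride 9 (not isolated)
Conditions: HCl (g), MeOH (1.1 equiv), Et2O, 0 °C; then MeOH (excess), hexane, rt; filter; Et3N-washed alumina
Reagents that add atoms: methanol, CO
Why: In the Pinner reaction HCl-promoted addition of methanol gives the imidate hydrochloride, whose methanolysis should give the trimethyl orthoester with loss of NH4Cl, and benzyl and methyl aryl ethers tolerate anhydrous HCl at 0 °C.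

Step 5
Reactants: 5 (2Z,4R)-3-[4-(benzyloxy)-3-methoxyphenyl]pent-2-ene-1,4-diol; 10 1-(benzyloxy)-2-methoxy-4-(3,3,3-trimethoxypropyl)benzene
Product: 13 (3R,4S)-3-[4-(benzyloxy)-3-methoxybenzyl]-4-[(Z)-1-[4-(benzyloxy)-3-methoxyphenyl]prop-1-en-1-yl]dihydrofuran-2(3H)-one, via cyclic orthoester 11 (not isolated), via cyclic ketene acetal 12 (not isolated)
Conditions: 10 (1.3 equiv), pivalic acid (10 mol%), toluene, 80 °C, MeOH swept out; then mesitylene, 160 °C
Reagents that add atoms: none
Why: Acid-catalysed exchange ties both hydroxyls of 5 to the orthoester carbon (11), loss of methanol gives the 2-alkylidene-4,7-dihydro-1,3-dioxepine 12, and a [3,3] shift joins the exocyclic ketene-acetal carbon to the unsubstituted ring-alkene carbon while the secondary allylic C–O bond breaks, so that the acetal carbon becomes the lactone carbonyl. The closest known reaction type is the Johnson–Claisen rearrangement of (Z)-but-2-ene-1,4-diols with orthoesters to β-vinyl-γ-butyrolactones, here applied to a substituted diol and a substituted orthoester. The butanolide closes by contraction of the seven-membered ring: O1, C2 and C5 are already linked in 12 and the new C3–C4 bond spans the dioxepine through a bicyclo[3.2.1]-like chair array, so no separate lactonisation is needed. C4 is controlled by the (R)-carbinol, because the shift is suprafacial and the methyl group must sit outside (pseudo-equatorial) to escape 1,3-allylic strain with the cis ring CH2O, which opens one alkene face only and should give the (4S) lactone with a (Z)-propenyl group; C3 is controlled by the chair with the benzyl group pseudo-equatorial (E-ketene acetal, E/Z exchange being fast under the acid), which gives the trans (3R) arrangement, also the thermodynamic one. The step needs regioselectivity between the two allylic C–O bonds, secured by cleavage of the secondary C–O bond with bond formation at the CH terminus and not at the fully substituted aryl-bearing carbon, and by forming the cyclic orthoester at 80 °C before thermolysis so that acyclic mixed orthoesters do not rearrange. The methyl-bearing carbinol carbon ends as the distal alkene carbon and is removed in step 6.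

Step 6
Reactants: 13 (3R,4S)-3-[4-(benzyloxy)-3-methoxybenzyl]-4-[(Z)-1-[4-(benzyloxy)-3-methoxyphenyl]prop-1-en-1-yl]dihydrofuran-2(3H)-one
Product: 14 (3R,4R)-3-[4-(benzyloxy)-3-methoxybenzyl]-4-[4-(benzyloxy)-3-methoxybenzoyl]dihydrofuran-2(3H)-one
Conditions: O3, CH2Cl2/MeOH, NaHCO3, −78 °C, Sudan Red 7B end point; then Me2S, −78 °C → rt
Reagents that add atoms: ozone, [O-][O+]=O
Why: Ozonolysis of the electron-rich trisubstituted styrene, faster than attack on the arenes, with reductive work-up should excise the stereocontrol carbon as acetaldehyde and unveil the aryl ketone, leaving C3 untouched and C4 in its favoured trans arrangement.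

Step 7
Reactants: 14 (3R,4R)-3-[4-(benzyloxy)-3-methoxybenzyl]-4-[4-(benzyloxy)-3-methoxybenzoyl]dihydrofuran-2(3H)-one
Product: 15 (3R,4R)-3-[4-(benzyloxy)-3-methoxybenzyl]-4-[(S)-[4-(benzyloxy)-3-methoxyphenyl](hydroxy)methyl]dihydrofuran-2(3H)-one
Conditions: LiBH(s-Bu)3 (1.2 equiv), THF, −78 °C; AcOH, −78 °C; then pH 7 buffer, 30% H2O2, 0 °C
Reagents that add atoms: none
Why: In this Felkin–Anh-controlled reduction of an α-branched aryl ketone the benzyl-bearing ring carbon C3 stands anti to the bulky hydride, the carbonyl oxygen lies on the side of the ring CH2O and hydride passes the C4–H, which should give the (S)-carbinol, while −78 °C and the acidic quench keep the lactone from reduction and the new alkoxide from translactonisation.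

Step 8
Reactants: 15 (3R,4R)-3-[4-(benzyloxy)-3-methoxybenzyl]-4-[(S)-[4-(benzyloxy)-3-methoxyphenyl](hydroxy)methyl]dihydrofuran-2(3H)-one
Product: 16 (3R,4R)-4-[(S)-hydroxy(4-hydroxy-3-methoxyphenyl)methyl]-3-(4-hydroxy-3-methoxybenzyl)dihydrofuran-2(3H)-one
Conditions: H2 (1 atm), 10% Pd/C, EtOAc, rt, stopped at full conversion
Reagents that add atoms: none
Why: Hydrogenolysis of the two aryl benzyl ethers over Pd/C in a neutral aprotic medium should be much faster than loss of the secondary benzylic hydroxyl, and no stereocentre is touched.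

**Compound list**

1 | 1-(benzyloxy)-4-bromo-2-methoxybenzene | Brc1ccc(OCc2ccccc2)c(OC)c1 | starting material
2 | (R)-but-3-yn-2-ol | C[C@@H](O)C#C | starting material
3 | [4-(benzyloxy)-3-methoxyphenyl]magnesium bromide | Br[Mg]c1ccc(OCc2ccccc2)c(OC)c1 | intermediate
4 | (R)-4-[4-(benzyloxy)-3-methoxyphenyl]-5-methyl-2,5-dihydro-1,2-oxamagnesole (chelated vinylmagnesium alkoxide) | C[C@H]1O[Mg]C=C1c1ccc(OCc2ccccc2)c(OC)c1 | intermediate
5 | (2Z,4R)-3-[4-(benzyloxy)-3-methoxyphenyl]pent-2-ene-1,4-diol | C[C@@H](O)/C(=C\CO)c1ccc(OCc2ccccc2)c(OC)c1 | intermediate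
6 | [4-(benzyloxy)-3-methoxyphenyl]methanol | OCc1ccc(OCc2ccccc2)c(OC)c1 | starting material
7 | 1-(benzyloxy)-4-(bromomethyl)-2-methoxybenzene | BrCc1ccc(OCc2ccccc2)c(OC)c1 | intermediate
8 | 3-[4-(benzyloxy)-3-methoxyphenyl]propanenitrile | N#CCCc1ccc(OCc2ccccc2)c(OC)c1 | intermediate
9 | methyl 3-[4-(benzyloxy)-3-methoxyphenyl]propanimidate hydrochloride | COC(=N)CCc1ccc(OCc2ccccc2)c(OC)c1.Cl | intermediate
10 | 1-(benzyloxy)-2-methoxy-4-(3,3,3-trimethoxypropyl)benzene | COC(OC)(OC)CCc1ccc(OCc2ccccc2)c(OC)c1 | intermediate
11 | (4R)-2-methoxy-4-methyl-5-[4-(benzyloxy)-3-methoxyphenyl]-2-[2-[4-(benzyloxy)-3-methoxyphenyl]ethyl]-4,7-dihydro-1,3-dioxepine (both epimers at the orthoester carbon) | COC1(CCc2ccc(OCc3ccccc3)c(OC)c2)OCC=C(c2ccc(OCc3ccccc3)c(OC)c2)[C@@H](C)O1 | intermediate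
12 | (4R,E)-4-methyl-5-[4-(benzyloxy)-3-methoxyphenyl]-2-[2-[4-(benzyloxy)-3-methoxyphenyl]ethylidene]-4,7-dihydro-1,3-dioxepine | C[C@H]1O/C(=C/Cc2ccc(OCc3ccccc3)c(OC)c2)OCC=C1c1ccc(OCc2ccccc2)c(OC)c1 | intermediate
13 | (3R,4S)-3-[4-(benzyloxy)-3-methoxybenzyl]-4-[(Z)-1-[4-(benzyloxy)-3-methoxyphenyl]prop-1-en-1-yl]dihydrofuran-2(3H)-one | COc1cc(C[C@H]2C(=O)OC[C@@H]2/C(=C/C)c2ccc(OCc3ccccc3)c(OC)c2)ccc1OCc1ccccc1 | intermediate
14 | (3R,4R)-3-[4-(benzyloxy)-3-methoxybenzyl]-4-[4-(benzyloxy)-3-methoxybenzoyl]dihydrofuran-2(3H)-one | COc1cc(C[C@H]2C(=O)OC[C@@H]2C(=O)c2ccc(OCc3ccccc3)c(OC)c2)ccc1OCc1ccccc1 | intermediate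
15 | (3R,4R)-3-[4-(benzyloxy)-3-methoxybenzyl]-4-[(S)-[4-(benzyloxy)-3-methoxyphenyl](hydroxy)methyl]dihydrofuran-2(3H)-one | COc1cc(C[C@H]2C(=O)OC[C@@H]2[C@H](O)c2ccc(OCc3ccccc3)c(OC)c2)ccc1OCc1ccccc1 | intermediate
16 | (3R,4R)-4-[(S)-hydroxy(4-hydroxy-3-methoxyphenyl)methyl]-3-(4-hydroxy-3-methoxybenzyl)dihydrofuran-2(3H)-one | COc1cc(C[C@H]2C(=O)OC[C@@H]2[C@H](O)c2ccc(O)c(OC)c2)ccc1O | target

**Step count**

Total: 8 steps. Longest linear sequence: 7 steps (6 to 16 through steps 2 to 8).

**Steps most likely to fail**

Step 5. Exchange of the bulky orthoester may stop at acyclic mixed orthoesters, which can rearrange through the primary allylic oxygen to a quaternary centre. The transition state with the benzyl group pseudo-axial may also compete and erode the configuration at C3. The fallback separates ring contraction from benzyl introduction. It sets out from 5, which is heated with commercial trimethyl orthoacetate (pivalic acid cat., 140 °C) in the same ring-contracting Johnson–Claisen rearrangement. This should give (S)-4-[(Z)-1-[4-(benzyloxy)-3-methoxyphenyl]prop-1-en-1-yl]dihydrofuran-2(3H)-one F1. Its lithium enolate (LiN(SiMe3)2, THF, −78 °C) is then alkylated with bromide 7 anti to the C4 substituent, the usual trans-selective benzylation of 4-substituted butanolides, and the route is rejoined at 13.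

Step 1. Arylmagnesiation of the hindered secondary alkoxide may be slow, deprotonation of the terminal alkyne may stall the addition, and the aryl Grignard reagent may be lost to formaldehyde. The fallback builds the (Z)-enediol through a butenolide and sets out from 2. Double deprotonation (n-BuLi, 2.1 equiv, THF, −78 °C) and carboxylation with CO2 should give (R)-4-hydroxypent-2-ynoic acid F2, which Me3SiCHN2 (toluene/MeOH) converts to methyl (R)-4-hydroxypent-2-ynoate F3. CuOAc-catalysed syn-hydroarylation with commercial [4-(benzyloxy)-3-methoxyphenyl]boronic acid (MeOH, rt) places the aryl group on the β-carbon, and the (Z)-γ-hydroxy enoate lactonises in the flask to (R)-4-[4-(benzyloxy)-3-methoxyphenyl]-5-methylfuran-2(5H)-one F4. Reduction with i-Bu2AlH (CH2Cl2, −78 → 0 °C) opens the butenolide to the diol and the route is rejoined at 5.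

Step 7. Hydride may add to the wrong face of the aroyl carbonyl if the substrate bias is weak, and the lithium alkoxide formed may translactonise or the basic reagent may enolise C4. The fallback replaces substrate control by catalyst control under non-basic conditions. It sets out from 14 and uses Noyori asymmetric transfer hydrogenation with RuCl(p-cymene)[(S,S)-TsDPEN] (a divalent ruthenium complex) in HCO2H/Et3N at rt. The catalyst's aryl/alkyl discrimination should give the (S)-carbinol without an alkoxide intermediate, and the route is rejoined directly at 15; no further compound arises on this path (F0).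

**Further compounds**

F1 | step 5 | (S)-4-[(Z)-1-[4-(benzyloxy)-3-methoxyphenyl]prop-1-en-1-yl]dihydrofuran-2(3H)-one | O=C1OC[C@@H](C1)/C(=C/C)c1ccc(OCc2ccccc2)c(OC)c1
F2 | step 1 | (R)-4-hydroxypent-2-ynoic acid | C[C@@H](O)C#CC(=O)O
F3 | step 1 | methyl (R)-4-hydroxypent-2-ynoate | C[C@@H](O)C#CC(=O)OC
F4 | step 1 | (R)-4-[4-(benzyloxy)-3-methoxyphenyl]-5-methylfuran-2(5H)-one | C[C@H]1OC(=O)C=C1c1ccc(OCc2ccccc2)c(OC)c1
F0 | step 7 | none | none
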